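Assumption: the (2R,3R)-trans enantiomer encoded in the SMILES is the required target, and 2-bromo-4-iodophenol, the Ru catalyst and the phosphine ligand are purchased.

## Retrosynthetic overview

1. The target (16) comes from trans-benzodioxane ester 14 by ester reduction and global desilylation; the 1,4-dioxane is the only ring made, and all three benzene rings are bought.
2. The dioxane ring is closed by a stereoretentive intramolecular Pd-catalysed C(aryl)–O coupling of a benzylic alcohol onto an ortho-bromide (13 → 14), not by biomimetic phenol oxidative coupling or a diol/Mitsunobu closure.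
3. The stilbene comes from an iodide-selective Heck coupling of 8 with styrene 12, run before ring closure.
4. Both stereocentres come from one Ru-catalysed transfer hydrogenation with dynamic kinetic resolution (ATH–DKR) of the racemic α-aryloxy β-keto ester 7. This is the key step.
5. Keto ester 7 comes from aldol addition and oxidation of aryloxyacetate 3 (from 2-bromo-4-iodophenol) with TBS-syringaldehyde 5.

## Route

**Step 1**
Reactants: 1, 2-bromo-4-iodophenol; 2, ethyl bromoacetate
Product: 3, ethyl 2-(2-bromo-4-iodophenoxy)acetate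
Conditions: K2CO3, acetone, reflux
Reagents that add atoms: ethyl bromoacetate (2), CCOC(=O)CBr
Why: Williamson ether synthesis; the phenoxide is the only nucleophile and the α-bromo ester is an excellent SN2 electrophile.

**Step 2**
Reactants: 4, syringaldehyde (4-hydroxy-3,5-dimethoxybenzaldehyde)
Product: 5, 4-[(tert-butyldimethylsilyl)oxy]-3,5-dimethoxybenzaldehyde
Conditions: TBSCl, imidazole, DMF, rt
Reagents that add atoms: tert-butyldimethylsilyl chloride, CC(C)(C)[Si](C)(C)Cl
Why: Standard phenol silylation keeps the aldehyde electrophilic (no phenoxide) and masks the phenol through the base and Pd steps.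

**Step 3**
Reactants: 3, ethyl 2-(2-bromo-4-iodophenoxy)acetate; 5, TBS-syringaldehyde
Product: 6, ethyl 2-(2-bromo-4-iodophenoxy)-3-hydroxy-3-[4-(TBSO)-3,5-dimethoxyphenyl]propanoate (racemic, syn/anti mixture)
Conditions: LDA, THF, −78 °C; then 5, −78 °C; AcOH quench
Reagents that add atoms: none (both partners are numbered reactants)
Why: Lithium ester-enolate aldol addition; ester deprotonation is far faster than any attack on the aryl halides at −78 °C, and the stereochemical outcome is irrelevant because both centres are erased in step 4.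

**Step 4**
Reactants: 6, aldol adduct
Product: 7, ethyl 2-(2-bromo-4-iodophenoxy)-3-oxo-3-[4-(TBSO)-3,5-dimethoxyphenyl]propanoate (racemic, configurationally labile at C2)
Conditions: DMP, NaHCO3, CH2Cl2, 0 °C → rt
Reagents that add atoms: none
Why: Dess–Martin oxidation of the secondary benzylic alcohol gives the β-keto ester whose doubly activated α-H makes it a DKR substrate; silyl ether and aryl halides are inert.

**Step 5 (key step)**
Reactants: 7, racemic α-aryloxy β-keto ester
Product: 8, ethyl (2S,3R)-2-(2-bromo-4-iodophenoxy)-3-hydroxy-3-[4-(TBSO)-3,5-dimethoxyphenyl]propanoate (syn/threo)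
Conditions: RuCl[(S,S)-TsDPEN](p-cymene) (2 mol%), HCO2H/Et3N (5:2), CH2Cl2, 30 °C
Reagents that add atoms: none (adds H only)
Why: Noyori–Ikariya asymmetric transfer hydrogenation with dynamic kinetic resolution: the α-centre racemises rapidly through the enol while the (S,S)-Ru hydride reduces the aryl ketone via the usual CH/π-organised outer-sphere transition state to the (3R)-carbinol, and the non-chelated Felkin-type preference established for α-alkoxy β-keto esters gives the syn (2S,3R) isomer. The α-aryloxy substrate is a close extension of that class, and this one step sets both stereocentres.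

**Step 6**
Reactants: 9, 3,5-dihydroxybenzaldehyde
Product: 10, 3,5-bis[(tert-butyldimethylsilyl)oxy]benzaldehyde
Conditions: TBSCl, imidazole, DMF, rt
Reagents that add atoms: tert-butyldimethylsilyl chloride, CC(C)(C)[Si](C)(C)Cl
Why: Standard bis-silylation gives phenol protection that is removed together with the syringyl TBS group in the last step.

**Step 7**
Reactants: 10, 3,5-bis(TBSO)benzaldehyde; 11, methyltriphenylphosphonium bromide
Product: 12, 1-ethenyl-3,5-bis[(tert-butyldimethylsilyl)oxy]benzene
Conditions: Ph3PCH3Br, n-BuLi, THF, 0 °C → rt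
Reagents that add atoms: methyltriphenylphosphonium bromide (11; delivers CH2), C[P+](c1ccccc1)(c1ccccc1)c1ccccc1.[Br-]
Why: Wittig methylenation of a non-enolisable aryl aldehyde; aryl silyl ethers tolerate the non-stabilised ylide.

**Step 8**
Reactants: 8, (2S,3R)-hydroxy ester; 12, 3,5-bis(TBSO)styrene
Product: 13, ethyl (2S,3R)-2-{2-bromo-4-[(E)-2-(3,5-bis(TBSO)phenyl)ethenyl]phenoxy}-3-hydroxy-3-[4-(TBSO)-3,5-dimethoxyphenyl]propanoate
Conditions: Pd(OAc)2 (5 mol%), P(o-tol)3 (10 mol%), Et3N, MeCN, 70 °C
Reagents that add atoms: none (both partners are numbered reactants)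
Why: Mizoroki–Heck reaction; oxidative addition to C–I is much faster than to the hindered, electron-rich ortho C–Br, syn-insertion/syn-β-hydride elimination gives the E-stilbene, and Et3N does not disturb the stereocentres.

**Step 9**
Reactants: 13, bromo stilbene hydroxy ester
Product: 14, ethyl (2S,3R)-6-[(E)-2-(3,5-bis(TBSO)phenyl)ethenyl]-3-[4-(TBSO)-3,5-dimethoxyphenyl]-2,3-dihydro-1,4-benzodioxine-2-carboxylate (trans)
Conditions: Pd(OAc)2 (5 mol%), 2-(di-tert-butylphosphino)-1,1′-binaphthyl (6 mol%), Cs2CO3, toluene, 70 °C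
Reagents that add atoms: none
Why: Buchwald-type intramolecular Pd-catalysed C(aryl)–O etherification; the benzylic C–O bond is never broken, so C3 is retained and the syn precursor gives the trans ring, with the bulky ligand favouring C–O reductive elimination over β-hydride elimination. Any cis ester arising from minor anti-8 can be epimerised at C2 (α to the ester) to the same trans enantiomer.

**Step 10**
Reactants: 14, trans-benzodioxane ester
Product: 15, {(2R,3R)-6-[(E)-2-(3,5-bis(TBSO)phenyl)ethenyl]-3-[4-(TBSO)-3,5-dimethoxyphenyl]-2,3-dihydro-1,4-benzodioxin-2-yl}methanol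
Conditions: LiBH4, THF, 0 °C → rt
Reagents that add atoms: none (adds H only)
Why: Chemoselective borohydride reduction of the activated α-aryloxy ester; no bond to a stereocentre is touched (the C2 descriptor changes S → R only through CIP priorities), and the stilbene and aryl silyl ethers are inert.

**Step 11**
Reactants: 15, tris-TBS derivative of the target
Product: 16, 5-[(E)-2-[(2R,3R)-3-(4-hydroxy-3,5-dimethoxyphenyl)-2-(hydroxymethyl)-2,3-dihydro-1,4-benzodioxin-6-yl]ethenyl]benzene-1,3-diol
Conditions: TBAF/AcOH (1:1), THF, 0 °C → rt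
Reagents that add atoms: none
Why: Fluoride-mediated cleavage of the three aryl silyl ethers; AcOH buffering prevents phenoxide-triggered quinone-methide opening of the benzylic aryl ether, so the trans-(2R,3R) ring is preserved.

## Compound list

1 | 2-bromo-4-iodophenol | Oc1ccc(I)cc1Br | starting material
2 | ethyl bromoacetate | CCOC(=O)CBr | starting material
3 | ethyl 2-(2-bromo-4-iodophenoxy)acetate | CCOC(=O)COc1ccc(I)cc1Br | intermediate
4 | syringaldehyde | COc1cc(C=O)cc(OC)c1O | starting material
5 | 4-[(tert-butyldimethylsilyl)oxy]-3,5-dimethoxybenzaldehyde | COc1cc(C=O)cc(OC)c1O[Si](C)(C)C(C)(C)C | intermediate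
6 | ethyl 2-(2-bromo-4-iodophenoxy)-3-hydroxy-3-[4-(TBSO)-3,5-dimethoxyphenyl]propanoate (racemic, diastereomer mixture) | CCOC(=O)C(Oc1ccc(I)cc1Br)C(O)c1cc(OC)c(O[Si](C)(C)C(C)(C)C)c(OC)c1 | intermediate
7 | ethyl 2-(2-bromo-4-iodophenoxy)-3-oxo-3-[4-(TBSO)-3,5-dimethoxyphenyl]propanoate (racemic) | CCOC(=O)C(Oc1ccc(I)cc1Br)C(=O)c1cc(OC)c(O[Si](C)(C)C(C)(C)C)c(OC)c1 | intermediate
8 | ethyl (2S,3R)-2-(2-bromo-4-iodophenoxy)-3-hydroxy-3-[4-(TBSO)-3,5-dimethoxyphenyl]propanoate | CCOC(=O)[C@@H](Oc1ccc(I)cc1Br)[C@H](O)c1cc(OC)c(O[Si](C)(C)C(C)(C)C)c(OC)c1 | intermediate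
9 | 3,5-dihydroxybenzaldehyde | O=Cc1cc(O)cc(O)c1 | starting material
10 | 3,5-bis[(tert-butyldimethylsilyl)oxy]benzaldehyde | O=Cc1cc(O[Si](C)(C)C(C)(C)C)cc(O[Si](C)(C)C(C)(C)C)c1 | intermediate
11 | methyltriphenylphosphonium bromide | C[P+](c1ccccc1)(c1ccccc1)c1ccccc1.[Br-] | starting material
12 | 1-ethenyl-3,5-bis[(tert-butyldimethylsilyl)oxy]benzene | C=Cc1cc(O[Si](C)(C)C(C)(C)C)cc(O[Si](C)(C)C(C)(C)C)c1 | intermediate
13 | ethyl (2S,3R)-2-{2-bromo-4-[(E)-2-(3,5-bis(TBSO)phenyl)ethenyl]phenoxy}-3-hydroxy-3-[4-(TBSO)-3,5-dimethoxyphenyl]propanoate | CCOC(=O)[C@@H](Oc1ccc(/C=C/c2cc(O[Si](C)(C)C(C)(C)C)cc(O[Si](C)(C)C(C)(C)C)c2)cc1Br)[C@H](O)c1cc(OC)c(O[Si](C)(C)C(C)(C)C)c(OC)c1 | intermediate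
14 | ethyl (2S,3R)-6-[(E)-2-(3,5-bis(TBSO)phenyl)ethenyl]-3-[4-(TBSO)-3,5-dimethoxyphenyl]-2,3-dihydro-1,4-benzodioxine-2-carboxylate | CCOC(=O)[C@H]1Oc2ccc(/C=C/c3cc(O[Si](C)(C)C(C)(C)C)cc(O[Si](C)(C)C(C)(C)C)c3)cc2O[C@@H]1c1cc(OC)c(O[Si](C)(C)C(C)(C)C)c(OC)c1 | intermediate
15 | {(2R,3R)-6-[(E)-2-(3,5-bis(TBSO)phenyl)ethenyl]-3-[4-(TBSO)-3,5-dimethoxyphenyl]-2,3-dihydro-1,4-benzodioxin-2-yl}methanol | OC[C@H]1Oc2ccc(/C=C/c3cc(O[Si](C)(C)C(C)(C)C)cc(O[Si](C)(C)C(C)(C)C)c3)cc2O[C@@H]1c1cc(OC)c(O[Si](C)(C)C(C)(C)C)c(OC)c1 | intermediate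
16 | 5-[(E)-2-[(2R,3R)-3-(4-hydroxy-3,5-dimethoxyphenyl)-2-(hydroxymethyl)-2,3-dihydro-1,4-benzodioxin-6-yl]ethenyl]benzene-1,3-diol | COc1cc([C@H]2Oc3cc(/C=C/c4cc(O)cc(O)c4)ccc3O[C@@H]2CO)cc(OC)c1O | target

## Summary

Total steps: 11.
Longest linear sequence: 8 (steps 1, 3, 4, 5, 8, 9, 10, 11).

Steps most likely to fail:

1. **Step 5 (ATH–DKR).** The electron-rich ketone and bulky ortho-bromoaryloxy group may give slow reduction or modest dr/ee. Fallback: set the same two centres with a chiral auxiliary instead. An Evans syn-glycolate aldol of (S)-4-benzyl-3-[(2-bromo-4-iodophenoxy)acetyl]oxazolidin-2-one (Bu2BOTf, Et3N) with aldehyde 5 gives the (2S,3R) adduct directly. Reductive auxiliary removal and primary-OH silylation then rejoin the route at the Heck step.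

2. **Step 9 (Pd C–O ring closure).** β-Hydride elimination of the Pd alkoxide (ketone plus hydrodebromination) or base-induced retro-aldol could compete. Fallback: close the ring through the other C–O bond. Replace the ortho-bromide by a protected ortho-phenol, reduce the ester, then unmask the phenol and cyclise under acid via the syringyl quinone methide or benzylic cation. This gives the thermodynamic trans-benzodioxane, with absolute configuration relayed from the non-epimerisable CH(OAr)CH2OH centre set in step 5.

3. **Step 8 (I-selective Heck).** Competing reaction at C–Br, partial desilylation or E/Z erosion could lower the yield. Fallback: build the stilbene by carbonyl olefination instead. Start from 3-bromo-4-hydroxybenzaldehyde (formyl masked as its acetal through the ATH step) in place of 1, close the dioxane first, then run an E-selective Horner–Wadsworth–Emmons reaction of the unmasked aldehyde with diethyl 3,5-bis(silyloxy)benzylphosphonate.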